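The route rests on the bond between ring carbon C4 of the oxolan-2-one and the exocyclic carbinol carbon. With the ring CH2–O carbon (C5) raised to a carboxyl group, these two atoms are the α- and β-carbons of a β-hydroxy acid, so an aldol addition to O-silylvanillin makes the bond and both new stereocentres in one operation. The precursor is the tert-butyl dioxolanone of (S)-2-arylmethylmalic acid: the α-hydroxy acid unit C2/C3 of the lactone is masked as the acetal, and its quaternary centre, bought as L-malic acid, relays the configuration. Borane reduction of the carboxyl group and transacylation then close the lactone.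

Key step: step 6

Remark: locants C2–C5 refer to the oxolan-2-one ring of the target; the LDA-derived enolate of the silyl ester is assumed to have the E(O) geometry usual for ester enolates in THF.

Step 1
Reactants: 1 vanillin
Product: 2 4-[(tert-butyldimethylsilyl)oxy]-3-methoxybenzaldehyde
Conditions: TBSCl, imidazole, DMF, rt
Reagents that add atoms: tert-butyldimethylsilyl chloride CC(C)(C)[Si](C)(C)Cl
Why: Imidazole-promoted silylation of the phenol; the aryl silyl ether withstands the amide bases and borane used later and is removed at the end by buffered fluoride, so that neither acid nor hydrogenolysis touches the benzylic alcohol.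

Step 2
Reactants: 2 4-[(tert-butyldimethylsilyl)oxy]-3-methoxybenzaldehyde
Product: 3 {4-[(tert-butyldimethylsilyl)oxy]-3-methoxyphenyl}methanol
Conditions: NaBH4, THF/MeOH, 0 °C
Reagents that add atoms: none
Why: Sodium borohydride reduction of the aromatic aldehyde to the benzylic alcohol is fast at 0 °C and leaves the aryl silyl ether intact.

Step 3
Reactants: 3 {4-[(tert-butyldimethylsilyl)oxy]-3-methoxyphenyl}methanol
Product: 4 [4-(bromomethyl)-2-methoxyphenoxy](tert-butyl)dimethylsilane
Conditions: CBr4, PPh3, CH2Cl2, 0 °C; short silica plug, used at once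
Reagents that add atoms: carbon tetrabromide BrC(Br)(Br)Br
Why: Appel reaction under neutral conditions converts the primary benzylic alcohol into the bromide without acid that would cleave the silyl ether; the electron-rich bromide is used at once.

Step 4
Reactants: 5 (S)-malic acid
Product: 6 [(2S,4S)-2-tert-butyl-5-oxo-1,3-dioxolan-4-yl]acetic acid
Conditions: t-BuCHO, TsOH (cat.), H2SO4 (cat.), pentane, reflux, Dean–Stark; recrystallisation
Reagents that add atoms: pivalaldehyde CC(C)(C)C=O
Why: Acid-catalysed acetalisation of the α-hydroxy acid unit with azeotropic removal of water (first stage of the self-regeneration of stereocentres) engages the five-membered 1,3-dioxolan-4-one and not the β-carboxyl group; the new acetal centre (2S) is set under thermodynamic control cis to the malic acid centre, and the cis isomer is purified by crystallisation.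

Step 5
Reactants: 6 [(2S,4S)-2-tert-butyl-5-oxo-1,3-dioxolan-4-yl]acetic acid; 4 [4-(bromomethyl)-2-methoxyphenoxy](tert-butyl)dimethylsilane
Product: 8 2-[(2S,4S)-2-tert-butyl-4-({4-[(tert-butyldimethylsilyl)oxy]-3-methoxyphenyl}methyl)-5-oxo-1,3-dioxolan-4-yl]acetic acid, via dilithium enolate carboxylate 7 (not isolated)
Conditions: LiHMDS (2.2 equiv), THF, −78 °C; then 4, −78 → −30 °C; cold 1 M HCl work-up
Reagents that add atoms: none
Why: Enolate alkylation with self-regeneration of the stereocentre: the carboxylate keeps the side chain from being deprotonated, the ring enolate is alkylated on the face opposite to the tert-butyl group, and the benzyl group therefore takes the place of hydrogen with retention to give the 4S quaternary centre.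

Step 6
Reactants: 8 2-[(2S,4S)-2-tert-butyl-4-({4-[(tert-butyldimethylsilyl)oxy]-3-methoxyphenyl}methyl)-5-oxo-1,3-dioxolan-4-yl]acetic acid; 2 4-[(tert-butyldimethylsilyl)oxy]-3-methoxybenzaldehyde
Product: 12 (2R,3R)-2-[(2S,4S)-2-tert-butyl-4-({4-[(tert-butyldimethylsilyl)oxy]-3-methoxyphenyl}methyl)-5-oxo-1,3-dioxolan-4-yl]-3-{4-[(tert-butyldimethylsilyl)oxy]-3-methoxyphenyl}-3-hydroxypropanoic acid, via trimethylsilyl ester 9 (not isolated), via lithium enolate 10 (not isolated), via lithium aldolate 11 (not isolated)
Conditions: LDA (1.0 equiv), THF, −78 °C, then TMSCl (1.0 equiv), −78 → 0 °C; LDA (1.15 equiv), −78 °C; 2, −78 °C; AcOH, −78 °C; aq. citric acid, 0 °C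
Reagents that add atoms: none
Why: The acid is silylated in the flask so that LDA forms the lithium ester enolate at −78 °C, where the β-acetal oxygen is not eliminated, and this enolate adds to aldehyde 2 through a closed six-membered chair (Zimmerman–Traxler) transition state; the closest known reaction type is the anti-selective aldol addition of ester or carboxylate enolates that bear a tertiary alkyl group on the α-carbon. No ring is closed. The α-centre (future ring C4, 2R) is controlled by the neighbouring quaternary dioxolanone carbon: the ring oxygen should take the inside position of the enolate (inside-alkoxy effect and least allylic strain), the trajectory anti to the benzyl group crosses the ring face that carries the cis tert-butyl group and is blocked, and the aldehyde should therefore add anti to the ring carbonyl carbon. The carbinol centre (3R) is controlled by the bulk of the same quaternary α-substituent, which makes its gauche contact with the aryl group of the aldehyde the dominant interaction in the chair and favours the anti adduct from either enolate geometry. The step needs this facial and anti selectivity and an aldolate that does not attack the dioxolanone carbonyl; the latter is secured by the low temperature, by the O-to-O shift of the silyl group that can only cap the aldolate, and by the fact that the competing lactone would carry three cis substituents.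

Step 7
Reactants: 12 (2R,3R)-2-[(2S,4S)-2-tert-butyl-4-({4-[(tert-butyldimethylsilyl)oxy]-3-methoxyphenyl}methyl)-5-oxo-1,3-dioxolan-4-yl]-3-{4-[(tert-butyldimethylsilyl)oxy]-3-methoxyphenyl}-3-hydroxypropanoic acid
Product: 14 (3S,4R)-3-({4-[(tert-butyldimethylsilyl)oxy]-3-methoxyphenyl}methyl)-4-[(R)-{4-[(tert-butyldimethylsilyl)oxy]-3-methoxyphenyl}(hydroxy)methyl]-3-hydroxyoxolan-2-one, via hydroxy dioxolanone 13 (not isolated)
Conditions: BH3·SMe2, THF, 0 °C → rt; MeOH; then Et3N, DMAP (cat.), CH2Cl2, rt
Reagents that add atoms: none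
Why: Chemoselective borane reduction of a carboxylic acid (through the acyloxyborane) in the presence of the less reactive acyl acetal, followed by base-catalysed 5-exo-trig transacylation of the primary alcohol onto the dioxolanone carbonyl with loss of pivalaldehyde; the benzylic hydroxyl should not compete because its lactone would carry three cis substituents, and no stereocentre is touched.

Step 8
Reactants: 14 (3S,4R)-3-({4-[(tert-butyldimethylsilyl)oxy]-3-methoxyphenyl}methyl)-4-[(R)-{4-[(tert-butyldimethylsilyl)oxy]-3-methoxyphenyl}(hydroxy)methyl]-3-hydroxyoxolan-2-one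
Product: 15 (3S,4R)-3-hydroxy-4-[(R)-hydroxy(4-hydroxy-3-methoxyphenyl)methyl]-3-[(4-hydroxy-3-methoxyphenyl)methyl]oxolan-2-one
Conditions: TBAF, AcOH, THF, 0 °C
Reagents that add atoms: none
Why: Fluoride-mediated cleavage of the two aryl silyl ethers; the acetic acid buffer keeps the medium near neutral so that the p-hydroxybenzylic alcohol neither eliminates to a quinone methide nor migrates the lactone.

Compound list
1 | vanillin (4-hydroxy-3-methoxybenzaldehyde) | COc1cc(C=O)ccc1O | starting material
2 | 4-[(tert-butyldimethylsilyl)oxy]-3-methoxybenzaldehyde | COc1cc(C=O)ccc1O[Si](C)(C)C(C)(C)C | intermediate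
3 | {4-[(tert-butyldimethylsilyl)oxy]-3-methoxyphenyl}methanol | COc1cc(CO)ccc1O[Si](C)(C)C(C)(C)C | intermediate
4 | [4-(bromomethyl)-2-methoxyphenoxy](tert-butyl)dimethylsilane | COc1cc(CBr)ccc1O[Si](C)(C)C(C)(C)C | intermediate
5 | (S)-malic acid (L-malic acid) | O[C@@H](CC(=O)O)C(=O)O | starting material
6 | [(2S,4S)-2-tert-butyl-5-oxo-1,3-dioxolan-4-yl]acetic acid (cis acetal) | O=C1O[C@@H](C(C)(C)C)O[C@H]1CC(=O)O | intermediate
7 | dilithium enolate carboxylate of 6 (ring enolate, side-chain carboxylate) | CC(C)(C)[C@@H]1OC([O-])=C(CC(=O)[O-])O1.[Li+].[Li+] | intermediate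
8 | 2-[(2S,4S)-2-tert-butyl-4-({4-[(tert-butyldimethylsilyl)oxy]-3-methoxyphenyl}methyl)-5-oxo-1,3-dioxolan-4-yl]acetic acid (benzyl trans to tert-butyl) | COc1cc(C[C@]2(O[C@H](C(C)(C)C)OC2=O)CC(=O)O)ccc1O[Si](C)(C)C(C)(C)C | intermediate
9 | trimethylsilyl ester of 8 | COc1cc(C[C@]2(O[C@H](C(C)(C)C)OC2=O)CC(=O)O[Si](C)(C)C)ccc1O[Si](C)(C)C(C)(C)C | intermediate
10 | lithium E(O)-enolate of 9 | COc1cc(C[C@]2(O[C@H](C(C)(C)C)OC2=O)/C=C(\O[Si](C)(C)C)[O-])ccc1O[Si](C)(C)C(C)(C)C.[Li+] | intermediate
11 | lithium aldolate of the anti adduct, carboxyl as trimethylsilyl ester | COc1cc(C[C@]2(O[C@H](C(C)(C)C)OC2=O)[C@H](C(=O)O[Si](C)(C)C)[C@@H]([O-])c2ccc(O[Si](C)(C)C(C)(C)C)c(OC)c2)ccc1O[Si](C)(C)C(C)(C)C.[Li+] | intermediate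
12 | (2R,3R)-2-[(2S,4S)-2-tert-butyl-4-({4-[(tert-butyldimethylsilyl)oxy]-3-methoxyphenyl}methyl)-5-oxo-1,3-dioxolan-4-yl]-3-{4-[(tert-butyldimethylsilyl)oxy]-3-methoxyphenyl}-3-hydroxypropanoic acid | COc1cc(C[C@]2(O[C@H](C(C)(C)C)OC2=O)[C@H](C(=O)O)[C@@H](O)c2ccc(O[Si](C)(C)C(C)(C)C)c(OC)c2)ccc1O[Si](C)(C)C(C)(C)C | intermediate
13 | (2S,5S)-2-tert-butyl-5-({4-[(tert-butyldimethylsilyl)oxy]-3-methoxyphenyl}methyl)-5-[(1R,2R)-1-{4-[(tert-butyldimethylsilyl)oxy]-3-methoxyphenyl}-1,3-dihydroxypropan-2-yl]-1,3-dioxolan-4-one | COc1cc(C[C@]2(O[C@H](C(C)(C)C)OC2=O)[C@H](CO)[C@@H](O)c2ccc(O[Si](C)(C)C(C)(C)C)c(OC)c2)ccc1O[Si](C)(C)C(C)(C)C | intermediate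
14 | (3S,4R)-3-({4-[(tert-butyldimethylsilyl)oxy]-3-methoxyphenyl}methyl)-4-[(R)-{4-[(tert-butyldimethylsilyl)oxy]-3-methoxyphenyl}(hydroxy)methyl]-3-hydroxyoxolan-2-one | COc1cc(C[C@@]2(O)C(=O)OC[C@@H]2[C@@H](O)c2ccc(O[Si](C)(C)C(C)(C)C)c(OC)c2)ccc1O[Si](C)(C)C(C)(C)C | intermediate
15 | (3S,4R)-3-hydroxy-4-[(R)-hydroxy(4-hydroxy-3-methoxyphenyl)methyl]-3-[(4-hydroxy-3-methoxyphenyl)methyl]oxolan-2-one | COc1cc(C[C@@]2(O)C(=O)OC[C@@H]2[C@@H](O)c2ccc(O)c(OC)c2)ccc1O | target

Total step count: 8. Longest linear sequence: 7 steps (1 → 2 → 3 → 4 → 8 → 12 → 14 → 15; steps 1, 2, 3, 5, 6, 7, 8).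

Steps most likely to fail

Step 6 (key step). What may go wrong is poor π-facial discrimination at the enolate carbon next to the quaternary centre, which would give the epimer at the future C4, or retro-aldol cleavage and elimination of the ring oxygen if the enolate warms. The fallback replaces substrate control by a chiral auxiliary. It sets out from 8, which is coupled with (R)-4-benzyloxazolidin-2-one (PivCl, Et3N, LiCl, THF) to the imide F1. The magnesium chloride-catalysed anti-aldol addition of F1 to 2 (MgCl2, Et3N, TMSCl, EtOAc) should give the silylated anti adduct F2, with both centres fixed by the auxiliary through the chelated Z-enolate. NaBH4 in THF/water removes the auxiliary reductively, and the freed primary alcohol closes the lactone on the dioxolanone to the benzylic trimethylsilyl ether F3. Aqueous citric acid removes the trimethylsilyl group, and the route is rejoined at 14.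

Step 7. What may go wrong is loss of chemoselectivity: hydride delivery to the acyl acetal before the hindered carboxyl group is reduced, or ionisation of the electron-rich benzylic alcohol by the Lewis acidic borane. The fallback activates the carboxyl group and uses a nucleophilic hydride. It sets out from 12, which isobutyl chloroformate and N-methylmorpholine (THF, −15 °C) convert into the mixed carbonic anhydride F4. Aqueous NaBH4 at −15 °C reduces F4 to the hydroxy dioxolanone 13, where the route is rejoined; 13 lactonises to 14 as in step 7.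

Step 5. What may go wrong is decomposition of the electron-rich silyloxybenzyl bromide (ionisation and self-condensation) faster than C-alkylation of the hindered dianion. The fallback uses a robust electrophile and exchanges the protecting group before any benzylic alcohol exists. It sets out from 6, whose dianion 7 is alkylated with commercial 4-(benzyloxy)-3-methoxybenzyl bromide to the benzyl ether F5. Hydrogenolysis (H2, Pd/C, EtOAc) gives the phenol F6, and TBSCl/imidazole (DMF) gives the bis-silyl compound F7. AcOH/THF/water hydrolyses only the silyl ester of F7, and the route is rejoined at 8.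

Further compounds
F1 | step 6 | (4R)-4-benzyl-3-{2-[(2S,4S)-2-tert-butyl-4-({4-[(tert-butyldimethylsilyl)oxy]-3-methoxyphenyl}methyl)-5-oxo-1,3-dioxolan-4-yl]acetyl}-1,3-oxazolidin-2-one | COc1cc(C[C@]2(O[C@H](C(C)(C)C)OC2=O)CC(=O)N2[C@H](Cc3ccccc3)COC2=O)ccc1O[Si](C)(C)C(C)(C)C
F2 | step 6 | anti-aldol adduct of F1 and 2 as its trimethylsilyl ether (2R,3R in the acyl chain) | COc1cc(C[C@]2(O[C@H](C(C)(C)C)OC2=O)[C@H](C(=O)N2[C@H](Cc3ccccc3)COC2=O)[C@@H](O[Si](C)(C)C)c2ccc(O[Si](C)(C)C(C)(C)C)c(OC)c2)ccc1O[Si](C)(C)C(C)(C)C
F3 | step 6 | benzylic O-trimethylsilyl ether of 14 | COc1cc(C[C@@]2(O)C(=O)OC[C@@H]2[C@@H](O[Si](C)(C)C)c2ccc(O[Si](C)(C)C(C)(C)C)c(OC)c2)ccc1O[Si](C)(C)C(C)(C)C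
F4 | step 7 | mixed anhydride of 12 with isobutyl hydrogen carbonate | COc1cc(C[C@]2(O[C@H](C(C)(C)C)OC2=O)[C@H](C(=O)OC(=O)OCC(C)C)[C@@H](O)c2ccc(O[Si](C)(C)C(C)(C)C)c(OC)c2)ccc1O[Si](C)(C)C(C)(C)C
F5 | step 5 | 2-[(2S,4S)-4-{[4-(benzyloxy)-3-methoxyphenyl]methyl}-2-tert-butyl-5-oxo-1,3-dioxolan-4-yl]acetic acid | COc1cc(C[C@]2(O[C@H](C(C)(C)C)OC2=O)CC(=O)O)ccc1OCc1ccccc1
F6 | step 5 | 2-[(2S,4S)-2-tert-butyl-4-[(4-hydroxy-3-methoxyphenyl)methyl]-5-oxo-1,3-dioxolan-4-yl]acetic acid | COc1cc(C[C@]2(O[C@H](C(C)(C)C)OC2=O)CC(=O)O)ccc1O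
F7 | step 5 | tert-butyldimethylsilyl ester of 8 | COc1cc(C[C@]2(O[C@H](C(C)(C)C)OC2=O)CC(=O)O[Si](C)(C)C(C)(C)C)ccc1O[Si](C)(C)C(C)(C)C
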